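The data were computed with constants of no real substance; noise was put on by code.

I decided to count turnovers of substrate and to leave the curves alone.

| setting | Thursday's | Sunday's | Saturday's | Wednesday's | Tuesday's |
|---|---|---|---|---|---|
| substrate | 120 mM | 72.0 mM | 120 mM | 180 mM | 600 mM |
| target |  |  | 60.0 mM |  |  |
| time |  |  |  |  | 190 s |

- Thursday's run (time / s: [target] / mM): 24: 9.9; 48: 21.2; 71: 30.4; 95: 42.0; 120: 51.6; 140: 58.6; 170: 71.0; 190: 77.1
- Sunday's run (time / s: [target] / mM): 24: 5.6; 48: 11.7; 71: 18.5; 95: 23.5; 120: 27.9; 140: 32.0; 170: 38.3; 190: 42.7
- Saturday's run (time / s: [target] / mM): 24: 77.4; 48: 93.9; 71: 109.0; 95: 123.4; 120: 133.7; 140: 142.7; 170: 152.6; 190: 156.9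
- Wednesday's run (time / s: [target] / mM): 24: 16.0; 48: 33.7; 71: 50.2; 95: 68.0; 120: 86.2; 140: 100.7; 170: 118.2; 190: 128.6

(readings scatter by 0.6 mM)

- Overall: substrate -> target.
- Constant volume, constant temperature.
- An order is taken over about fifteen percent of the charge, up and down.

- how the opening rate goes with [substrate] round the charge of the Thursday's run: the exponent of the rate at two percent of substrate gone to target (one fixed amount of target, the same in the runs compared)
- the Sunday's run starts with 48.0 mM less of substrate than the Thursday's run, and with no target. Compared where both hold the same amount of substrate, once fifteen percent of what the Sunday's run was charged with has turned into target, is the Sunday's run faster, slower or alike (within a tenth)?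
- target in the Tuesday's run at 190 s, as a share of the substrate charged

I read the rate per substrate from the first reading of two flasks. Thursday's flask, charged with substrate alone, gave

0.00359 s⁻¹

and Saturday's flask, charged with target, gave

0.00653 s⁻¹

so Saturday's substrate turned faster than Thursday's. This is autocatalysis. Dividing the difference by the difference in mean target over those intervals, I got a gain per unit of target and, by subtraction, a seed rate at no target:

gain = 0.0461 M⁻¹ s⁻¹

seed rate = 0.00336 s⁻¹

These gave a ladder of times, fastest first. Tuesday's flask, once its charge stands as target, has 36.1 s; Saturday's opening has 153 s; Thursday's opening has 279 s; the seed has 298 s. So in Tuesday's flask I expected the seed to start things within the asked 190 s, and the top rung to carry them on.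

The turnover count is time multiplied by the seed rate plus gain times the charge. For Tuesday's flask:

count = (seed + gain·c_substrate)·t = 5.90

share left = (seed + gain·c_substrate)/(gain·c_substrate + seed·e^count) = 2.49%

That put target at 97.5%. At fixed target this rate goes with c_substrate, order 1. At equal substrate, Thursday's flask holds 48.0 mM more target than Sunday's; near Sunday's second reading, Sunday's rate is 0.638 of Thursday's, so slower.

The forecast said 1, slower and 97%, on the ground that “target accelerates its own formation”; my share stood slightly above its figure.

The flask gave 1.0, slower and 97.3%.

    substrate → target (0.001020 s⁻¹)
    substrate + target → 2 target (0.04430 M⁻¹ s⁻¹)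
    substrate → target (0.002530 s⁻¹)

Tuesday's flask reached 97.3% because substrate also passes into target unaided: with the third line of the scheme taken away, it stands at 87.4% at 190 s. With the constants of the scheme the count for Tuesday's flask is 5.72, against my estimated 5.90. Applied to Wednesday's flask, the count puts target at half of the charge at ln(2 + gain·c_substrate/seed)/(seed + gain·c_substrate) = 128 s, and the simulated time is 125 s.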